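**Retrosynthetic overview**

- Target ⇐ esterification of the C9 hydroxyl and Mitsunobu angeloylation (inversion at C3) of a 3,9‑diol ⇐ reductive enolate hydroxylation of a petasol‑type 9‑en‑8‑one ⇐ enolate isopropenylation at C7 of a bicyclic hydroxy enone.
- Rings A and B together ⇐ acid‑triggered transannular C5–C10 closure of an (E,E)‑cyclodeca‑1,5‑dienone, continued in the same flask through the 1,2‑H and 1,2‑methyl shifts (eudesmyl → eremophilyl cation) to the 9‑en‑8‑one.
- Ten‑membered ring ⇐ enolate/allylic bromide closure at C6–C7, the position of the farnesyl C1–C10 closure.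
- Open chain ⇐ isoprene + acetyl chloride (C7–C10, C1, C2) and a C5 enal acetate (C3–C6), joined at C2–C3 and resolved at C3.
- Order of ring formation: ten‑membered ring first, then both six‑membered rings in one step.

Assumption: isoprene, acetyl chloride, (2E)-3-methyl-4-oxobut-2-en-1-yl acetate (the industrial vitamin A C5 building block), 2-bromopropene, (2E)-3-methylpent-2-enoic acid and angelic acid are bought; eremophilane numbering (C3 carbinol, C4 and C5 methyl-bearing carbons, C7 isopropenyl carbon, C8 ketone, C9, C10 ring-fusion CH) is used for these carbons in every intermediate, open-chain and ten-membered ones included.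

**Route**

Step 1
Reactants: 1 isoprene; 2 acetyl chloride
Product: 3 (4E)-6-chloro-4-methylhex-4-en-2-one
Conditions: SnCl4 (0.2 equiv), CH2Cl2, −78 °C, 30 min; cold aq. NaHCO3
Reagents that add atoms: none
Why: Lewis-acid 1,4-chloroacylation of a 1,3-diene (Friedel–Crafts-type alkene acylation): the acylium ion attacks the CH2 next to the methyl-bearing carbon to give the tertiary allyl cation, chloride closes at the far terminus, and the s-trans diene gives the (E)-olefin.

Step 2
Reactants: 3 (4E)-6-chloro-4-methylhex-4-en-2-one; 4 (2E)-3-methyl-4-oxobut-2-en-1-yl acetate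
Product: 6 racemic (2E,6E)-4-hydroxy-3,7-dimethyl-9-oxodeca-2,6-dien-1-yl acetate, via trimethylsilyl ether 5 (not isolated)
Conditions: Cp2TiCl2 (0.2 equiv), Mn dust (2 equiv), Me3SiCl (2 equiv), 2,4,6-collidine (3 equiv), THF, 20 °C, slow addition of 4; then aq. citric acid, MeOH, 0 °C
Reagents that add atoms: none
Why: Barbier-type allylation mediated by Cp2TiCl (trivalent titanium, made in the flask from Cp2TiCl2 and Mn): the allyl radical drawn from 3 couples through its unsubstituted CH2 terminus with the titanium-bound conjugated aldehyde (the linear regiochemistry known for titanocene prenylation of enals), fast enough to keep the (E)-olefin, while the methyl ketone and allylic acetate are inert; C3 is formed racemic and resolved in step 3.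

Step 3
Reactants: 6 racemic (2E,6E)-4-hydroxy-3,7-dimethyl-9-oxodeca-2,6-dien-1-yl acetate
Product: 7 (2E,4S,6E)-4-hydroxy-3,7-dimethyl-9-oxodeca-2,6-dien-1-yl acetate
Conditions: Ti(OiPr)4 (0.1 equiv), D-(−)-diisopropyl tartrate (0.15 equiv), t-BuOOH (0.6 equiv), 4 Å sieves, CH2Cl2, −20 °C, to about 55% conversion
Reagents that add atoms: none
Why: Sharpless kinetic resolution of a secondary (E)-allylic alcohol: with D-(−)-diisopropyl tartrate the (R)-enantiomer is epoxidised much faster at its allylic olefin, so the (S)-alcohol, which carries C3 for the rest of the route, is recovered in high ee.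

Step 4
Reactants: 7 (2E,4S,6E)-4-hydroxy-3,7-dimethyl-9-oxodeca-2,6-dien-1-yl acetate
Product: 8 (4E,7S,8E)-7,10-dihydroxy-4,8-dimethyldeca-4,8-dien-2-one
Conditions: immobilised Candida antarctica lipase B, n-BuOH (5 equiv), t-BuOMe, 30 °C
Reagents that add atoms: none
Why: Lipase-catalysed transesterification to n-butanol removes the primary allylic acetate under neutral conditions, so the β,γ-unsaturated ketone is not conjugated and C3 is untouched.

Step 5
Reactants: 8 (4E,7S,8E)-7,10-dihydroxy-4,8-dimethyldeca-4,8-dien-2-one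
Product: 9 (4E,7S,8E)-10-bromo-7-hydroxy-4,8-dimethyldeca-4,8-dien-2-one
Conditions: N-bromosuccinimide (1.1 equiv), Me2S (1.2 equiv), CH2Cl2, −20 → 0 °C
Reagents that add atoms: N-bromosuccinimide, O=C1CCC(=O)N1Br
Why: Corey–Kim-type halogenation through the alkoxysulfonium salt converts only the unhindered primary allylic alcohol into the bromide, leaving the hindered secondary C3 carbinol and its configuration alone.

Step 6
Reactants: 9 (4E,7S,8E)-10-bromo-7-hydroxy-4,8-dimethyldeca-4,8-dien-2-one
Product: 12 (3E,6S,7E)-6-hydroxy-3,7-dimethylcyclodeca-3,7-dien-1-one, via acyclic silyl ether 10 (not isolated), via macrocyclic silyl ether 11 (not isolated)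
Conditions: 1-(trimethylsilyl)imidazole (1.2 equiv), CH2Cl2, 0 °C, evaporate; KN(SiMe3)2 (1.1 equiv, syringe pump, 8 h), THF (2 mM), −20 → 0 °C; aq. citric acid, MeOH, 0 °C
Reagents that add atoms: none
Why: Intramolecular enolate C-alkylation under high dilution, a laboratory copy of the farnesyl C1-to-C10 closure (allylic electrophile C6, enolate carbon C7): the more acidic C9 enolate cannot close because it would give an (E,E)-cycloocta-1,5-diene, proton exchange with unreacted ketone feeds the methyl-side enolate, and this closes the (E,E)-cyclodeca-1,5-diene by SN2 at the primary allylic bromide; the transient silyl ether keeps the C3 oxygen from becoming an alkoxide (anionic oxy-Cope) and C3 is not affected.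

Step 7
Reactants: 12 (3E,6S,7E)-6-hydroxy-3,7-dimethylcyclodeca-3,7-dien-1-one
Product: 15 (4aR,5R,6S)-6-hydroxy-4a,5-dimethyl-4,4a,5,6,7,8-hexahydronaphthalen-2(3H)-one, via macrocyclic trifluoroacetate 13 (not isolated), via eremophilane trifluoroacetate 14 (not isolated)
Conditions: (CF3CO)2O (1.1 equiv), CH2Cl2, −78 °C, 15 min; Tf2NH (0.2 equiv), (CF3)2CHOH/CH2Cl2 1:1, −40 → 0 °C; Et3N, MeOH, 0 °C
Reagents that add atoms: none
Why: Proposed new method: protonation of the C1=C10 olefin starts the chair–chair transannular C5→C10 closure that germacrone-type (E,E)-cyclodeca-1,5-dienones undergo with acid, the pseudo-equatorial C3 trifluoroacetoxy group choosing the ring face (C10 and then C5 are set from C3); the C4 cation, flanked by an ester too electron-poor to bridge or to give up its α-hydride and held in a non-nucleophilic medium, relays charge by the antiperiplanar 1,2-hydride shift (H5 to C4, setting C4) and 1,2-methyl shift (C10 to C5, setting C5) of the eremophilane biosynthesis, and the C10 cation loses H9 to the conjugated enone, the only product that cannot be re-protonated at carbon, so olefins from early proton loss are drawn back in; closest known reactions are the acid-induced transannular cyclisation of germacrone to eudesmanes and the epoxide-triggered (Westphalen-type) eudesmane-to-eremophilane methyl migration.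

Step 8
Reactants: 15 (4aR,5R,6S)-6-hydroxy-4a,5-dimethyl-4,4a,5,6,7,8-hexahydronaphthalen-2(3H)-one; 16 2-bromopropene
Product: 18 (3S,4aR,5R,6S)-6-hydroxy-4a,5-dimethyl-3-(prop-1-en-2-yl)-4,4a,5,6,7,8-hexahydronaphthalen-2(3H)-one, via zinc dienolate 17 (not isolated)
Conditions: LiN(iPr)2 (2.2 equiv), THF, −78 °C; ZnCl2 (2.4 equiv), −78 → 0 °C; Pd(dba)2 (5 mol %), P(t-Bu)3 (10 mol %), 16 (1.5 equiv), 25 °C; aq. NH4Cl
Reagents that add atoms: none
Why: Kinetic deprotonation of the enone at C7 (cross-conjugated dienolate), transmetalation to zinc and palladium-catalysed enolate alkenylation (Negishi-type coupling of a zinc enolate with an alkenyl bromide) deliver the isopropenyl group to the face opposite the angular C5 methyl (7S), and the weakly basic zinc enolate does not deprotonate the product, which is why this group is put on by C–C bond formation after the rings are made: protonating an isopropylidene enolate would bring the hydrogen, not the substituent, to that open face.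

Step 9
Reactants: 18 (3S,4aR,5R,6S)-6-hydroxy-4a,5-dimethyl-3-(prop-1-en-2-yl)-4,4a,5,6,7,8-hexahydronaphthalen-2(3H)-one
Product: 20 (1S,3S,4aR,5R,6S,8aR)-1,6-dihydroxy-4a,5-dimethyl-3-(prop-1-en-2-yl)octahydronaphthalen-2(1H)-one, via dilithium enolate 19 (not isolated)
Conditions: Li (2.5 equiv), NH3/THF, t-BuOH (1 equiv), −78 °C, 10 min; piperylene; evaporate NH3; THF, −78 °C, 2-(phenylsulfonyl)-3-phenyloxaziridine (1.3 equiv); aq. NH4Cl
Reagents that add atoms: 2-(phenylsulfonyl)-3-phenyloxaziridine, O=S(=O)(c1ccccc1)N1OC1c1ccccc1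
Why: Dissolving-metal (Birch-type) enone reduction gives, by axial protonation of C10 anti to the C5 methyl, the trans ring fusion (10R) and only the C8–C9 enolate, which the Davis oxaziridine hydroxylates at C9 from the open face away from the axial C5 methyl to give the equatorial 9S alcohol; the isolated isopropenyl group and C7 are untouched.

Step 10
Reactants: 20 (1S,3S,4aR,5R,6S,8aR)-1,6-dihydroxy-4a,5-dimethyl-3-(prop-1-en-2-yl)octahydronaphthalen-2(1H)-one; 21 (2E)-3-methylpent-2-enoic acid
Product: 22 (1S,3S,4aR,5R,6S,8aR)-6-hydroxy-4a,5-dimethyl-2-oxo-3-(prop-1-en-2-yl)decahydronaphthalen-1-yl (2E)-3-methylpent-2-enoate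
Conditions: DCC (1.3 equiv), DMAP (0.1 equiv), CH2Cl2, 0 → 20 °C
Reagents that add atoms: none
Why: Steglich esterification acylates the equatorial C9 hydroxyl while the C3 hydroxyl, axial and 1,3-diaxial to the C5 methyl, stays free; no stereocentre changes.

Step 11
Reactants: 22 (1S,3S,4aR,5R,6S,8aR)-6-hydroxy-4a,5-dimethyl-2-oxo-3-(prop-1-en-2-yl)decahydronaphthalen-1-yl (2E)-3-methylpent-2-enoate; 23 angelic acid
Product: 24 (1S,3S,4aR,5R,6R,8aR)-4a,5-dimethyl-6-{[(2Z)-2-methylbut-2-enoyl]oxy}-2-oxo-3-(prop-1-en-2-yl)decahydronaphthalen-1-yl (2E)-3-methylpent-2-enoate (CNP0301161.1)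
Conditions: PPh3 (3 equiv), diisopropyl azodicarboxylate (3 equiv), toluene, 0 → 25 °C
Reagents that add atoms: none
Why: Mitsunobu esterification: SN2 displacement of the activated axial C3 oxygen by angelate inverts C3 to the equatorial 3R ester of the target, and because the acid acts only as a nucleophile its Z geometry is kept.

**Compound list**

1 | isoprene | C=CC(C)=C | starting material
2 | acetyl chloride | CC(=O)Cl | starting material
3 | (4E)-6-chloro-4-methylhex-4-en-2-one | CC(=O)C/C(C)=C/CCl | intermediate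
4 | (2E)-3-methyl-4-oxobut-2-en-1-yl acetate | CC(=O)OC/C=C(\C)C=O | starting material
5 | racemic (2E,6E)-3,7-dimethyl-9-oxo-4-[(trimethylsilyl)oxy]deca-2,6-dien-1-yl acetate (not isolated) | CC(=O)OC/C=C(\C)C(O[Si](C)(C)C)C/C=C(\C)CC(C)=O | intermediate
6 | racemic (2E,6E)-4-hydroxy-3,7-dimethyl-9-oxodeca-2,6-dien-1-yl acetate | CC(=O)OC/C=C(\C)C(O)C/C=C(\C)CC(C)=O | intermediate
7 | (2E,4S,6E)-4-hydroxy-3,7-dimethyl-9-oxodeca-2,6-dien-1-yl acetate | CC(=O)OC/C=C(\C)[C@@H](O)C/C=C(\C)CC(C)=O | intermediate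
8 | (4E,7S,8E)-7,10-dihydroxy-4,8-dimethyldeca-4,8-dien-2-one | OC/C=C(\C)[C@@H](O)C/C=C(\C)CC(C)=O | intermediate
9 | (4E,7S,8E)-10-bromo-7-hydroxy-4,8-dimethyldeca-4,8-dien-2-one | BrC/C=C(\C)[C@@H](O)C/C=C(\C)CC(C)=O | intermediate
10 | (4E,7S,8E)-10-bromo-4,8-dimethyl-7-[(trimethylsilyl)oxy]deca-4,8-dien-2-one (not isolated) | BrC/C=C(\C)[C@@H](O[Si](C)(C)C)C/C=C(\C)CC(C)=O | intermediate
11 | (3E,6S,7E)-3,7-dimethyl-6-[(trimethylsilyl)oxy]cyclodeca-3,7-dien-1-one (not isolated) | O=C1CC/C=C(\C)[C@@H](O[Si](C)(C)C)C/C=C(\C)C1 | intermediate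
12 | (3E,6S,7E)-6-hydroxy-3,7-dimethylcyclodeca-3,7-dien-1-one | O=C1CC/C=C(\C)[C@@H](O)C/C=C(\C)C1 | intermediate
13 | (1S,2E,8E)-2,8-dimethyl-6-oxocyclodeca-2,8-dien-1-yl trifluoroacetate (not isolated) | O=C1CC/C=C(\C)[C@@H](OC(=O)C(F)(F)F)C/C=C(\C)C1 | intermediate
14 | (1R,2S,8aR)-1,8a-dimethyl-6-oxo-1,2,3,4,6,7,8,8a-octahydronaphthalen-2-yl trifluoroacetate (not isolated) | O=C1C=C2CC[C@H](OC(=O)C(F)(F)F)[C@H](C)[C@@]2(C)CC1 | intermediate
15 | (4aR,5R,6S)-6-hydroxy-4a,5-dimethyl-4,4a,5,6,7,8-hexahydronaphthalen-2(3H)-one | O=C1C=C2CC[C@H](O)[C@H](C)[C@@]2(C)CC1 | intermediate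
16 | 2-bromopropene | C=C(C)Br | starting material
17 | bis(chlorozinc) derivative of 15: C3 alkoxide and C7=C8 dienolate (not isolated) | Cl[Zn]OC1=CC[C@]2(C)[C@@H](C)[C@@H](O[Zn]Cl)CCC2=C1 | intermediate
18 | (3S,4aR,5R,6S)-6-hydroxy-4a,5-dimethyl-3-(prop-1-en-2-yl)-4,4a,5,6,7,8-hexahydronaphthalen-2(3H)-one (3-epi-petasol) | C=C(C)[C@@H]1C[C@]2(C)[C@@H](C)[C@@H](O)CCC2=CC1=O | intermediate
19 | dilithium salt of the 9,10-dihydro derivative of 18: C3 alkoxide and C8=C9 enolate, trans ring fusion (not isolated) | [Li+].[Li+].C=C(C)[C@@H]1C[C@]2(C)[C@@H](C)[C@@H]([O-])CC[C@H]2C=C1[O-] | intermediate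
20 | (1S,3S,4aR,5R,6S,8aR)-1,6-dihydroxy-4a,5-dimethyl-3-(prop-1-en-2-yl)octahydronaphthalen-2(1H)-one | C=C(C)[C@@H]1C[C@]2(C)[C@@H](C)[C@@H](O)CC[C@H]2[C@H](O)C1=O | intermediate
21 | (2E)-3-methylpent-2-enoic acid | CC/C(C)=C/C(=O)O | starting material
22 | (1S,3S,4aR,5R,6S,8aR)-6-hydroxy-4a,5-dimethyl-2-oxo-3-(prop-1-en-2-yl)decahydronaphthalen-1-yl (2E)-3-methylpent-2-enoate | C=C(C)[C@@H]1C[C@]2(C)[C@@H](C)[C@@H](O)CC[C@H]2[C@H](OC(=O)/C=C(\C)CC)C1=O | intermediate
23 | angelic acid, (2Z)-2-methylbut-2-enoic acid | C/C=C(/C)C(=O)O | starting material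
24 | CNP0301161.1, (1S,3S,4aR,5R,6R,8aR)-4a,5-dimethyl-6-{[(2Z)-2-methylbut-2-enoyl]oxy}-2-oxo-3-(prop-1-en-2-yl)decahydronaphthalen-1-yl (2E)-3-methylpent-2-enoate | C=C(C)[C@@H]1C[C@]2(C)[C@@H](C)[C@H](OC(=O)/C(C)=C\C)CC[C@H]2[C@H](OC(=O)/C=C(\C)CC)C1=O | target

**Step count and risks**

Total steps: 11. Longest linear sequence: 11 steps (from 1 and 2 to 24); compounds 4, 16, 21 and 23 enter as bought materials.

Most likely to fail, first: step 7. The eudesmyl cation may simply lose a proton and stop at eudesmenes, the allylic trifluoroacetate of a 4(5)-olefin may ionise, or ring closure may use the C3-axial conformer and give the separable C3,C4,C5 diastereomer. The fallback sets out from 13 and comes back at 14. Treat 13 with a weaker acid (camphorsulfonic acid, CH2Cl2, 0 → 20 °C) so the reaction stops at the eudesmane stage and the olefin isomers equilibrate to the tetrasubstituted olefin (2S,4aR)-1,4a-dimethyl-6-oxo-2,3,4,4a,5,6,7,8-octahydronaphthalen-2-yl trifluoroacetate F1. Epoxidise with mCPBA from the face opposite the angular methyl to (2S,4aR)-1,8a-epoxy-1,4a-dimethyl-6-oxodecahydronaphthalen-2-yl trifluoroacetate F2. Open it with BF3·OEt2 at −78 °C: the C–O bond remote from the ester breaks, the angular methyl moves to that carbon antiperiplanar to the oxygen, and H9 is lost, giving (1S,2S,8aS)-1-hydroxy-1,8a-dimethyl-6-oxo-1,2,3,4,6,7,8,8a-octahydronaphthalen-2-yl trifluoroacetate F3. Remove the tertiary hydroxyl by ionic hydrogenation (Et3SiH, BF3·OEt2, −40 °C); hydride reaches C4 from the face opposite the C5 methyl and the C3 ester, which gives 14, cleaved to 15 as in step 7.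

Second: step 6. Ring closure depends on the minor methyl-side enolate; O-alkylation, oligomers or olefin migration could win. The fallback sets out from 10 (isolated this time) and comes back at 12. Condense 10 with 1,1-dimethylhydrazine (MgSO4, Et2O) to (4E,7S,8E)-10-bromo-4,8-dimethyl-7-[(trimethylsilyl)oxy]deca-4,8-dien-2-one N,N-dimethylhydrazone F4. LiN(iPr)2 metallates a dimethylhydrazone only at the methyl group, so slow addition of F4 to the base in THF at −78 → 0 °C closes the ring regiospecifically to (3E,6S,7E)-3,7-dimethyl-6-[(trimethylsilyl)oxy]cyclodeca-3,7-dien-1-one N,N-dimethylhydrazone F5. Two-phase hydrolysis with aqueous oxalic acid removes the hydrazone and the silyl group and gives 12.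

Third: step 11. The C3 hydroxyl is axial, 1,3-diaxial to a methyl and next to a tertiary carbon, so E2 elimination can beat substitution. The fallback sets out from 18 and comes back at 24, setting C3 by thermodynamic reduction instead of SN2 inversion. Oxidise 18 with Dess–Martin periodinane to (4R,5R,7S)-eremophila-9,11-diene-3,8-dione F6. Run the dissolving-metal step as in step 9 but with Li (5 equiv) and t-BuOH (2 equiv): the C3 ketone is reduced to the equatorial alkoxide while the enone gives the enolate, and Davis oxidation then gives (3R,4R,5R,7S,9S,10R)-3,9-dihydroxyeremophil-11-en-8-one F7. Esterify the unhindered equatorial C3 hydroxyl with angelic acid 23 through the 2,4,6-trichlorobenzoyl mixed anhydride (Et3N, then DMAP, toluene) to (3R,4R,5R,7S,9S,10R)-9-hydroxy-8-oxoeremophil-11-en-3-yl (2Z)-2-methylbut-2-enoate F8. Steglich esterification of the C9 hydroxyl with 21 (DCC, DMAP) gives 24.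

Further compounds
F1 | step 7 | (2S,4aR)-1,4a-dimethyl-6-oxo-2,3,4,4a,5,6,7,8-octahydronaphthalen-2-yl trifluoroacetate | O=C1CCC2=C(C)[C@@H](OC(=O)C(F)(F)F)CC[C@]2(C)C1
F2 | step 7 | (2S,4aR)-1,8a-epoxy-1,4a-dimethyl-6-oxodecahydronaphthalen-2-yl trifluoroacetate, epoxide oxygen trans to the 4a-methyl | O=C1CC[C@@]2(O3)[C@@]3(C)[C@@H](OC(=O)C(F)(F)F)CC[C@]2(C)C1
F3 | step 7 | (1S,2S,8aS)-1-hydroxy-1,8a-dimethyl-6-oxo-1,2,3,4,6,7,8,8a-octahydronaphthalen-2-yl trifluoroacetate, hydroxyl trans to the 8a-methyl | O=C1C=C2CC[C@H](OC(=O)C(F)(F)F)[C@@](C)(O)[C@@]2(C)CC1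
F4 | step 6 | (4E,7S,8E)-10-bromo-4,8-dimethyl-7-[(trimethylsilyl)oxy]deca-4,8-dien-2-one N,N-dimethylhydrazone | BrC/C=C(\C)[C@@H](O[Si](C)(C)C)C/C=C(\C)C/C(C)=N/N(C)C
F5 | step 6 | (3E,6S,7E)-3,7-dimethyl-6-[(trimethylsilyl)oxy]cyclodeca-3,7-dien-1-one N,N-dimethylhydrazone | CN(C)N=C1CC/C=C(\C)[C@@H](O[Si](C)(C)C)C/C=C(\C)C1
F6 | step 11 | (4R,5R,7S)-eremophila-9,11-diene-3,8-dione | C=C(C)[C@@H]1C[C@]2(C)[C@@H](C)C(=O)CCC2=CC1=O
F7 | step 11 | (3R,4R,5R,7S,9S,10R)-3,9-dihydroxyeremophil-11-en-8-one | C=C(C)[C@@H]1C[C@]2(C)[C@@H](C)[C@H](O)CC[C@H]2[C@H](O)C1=O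
F8 | step 11 | (3R,4R,5R,7S,9S,10R)-9-hydroxy-8-oxoeremophil-11-en-3-yl (2Z)-2-methylbut-2-enoate | C=C(C)[C@@H]1C[C@]2(C)[C@@H](C)[C@H](OC(=O)/C(C)=C\C)CC[C@H]2[C@H](O)C1=O
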